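**Plan**
- Retrosynthesis: the five O-benzyl groups are cut first; then the C4–C4a bond of ring C, so that the C3 vanillate traces back to a 2-aryl-1,3-dioxolan-2-ylium ion spanning O3–C3–C4–O. That ion comes from a 3,4-diol and a vanillic ortho ester; the O1–C2 ether and the C2–aryl bond are cut last.
- Forward: ring B is joined to a three-carbon unit, ring A is hung on O1, the diol is freed and tied with the ortho ester into a temporary dioxolane ring, ring C is closed, and the benzyl groups are removed.
- Enabling feature: the acylated O3 and the C4 methylene sit on adjacent carbons, so the vanilloyl carbon can bridge O3 and a C4 oxygen. This makes C4 an alkylating carbon and leaves the ester on O3 when the ring opens. Ring A is a phloroglucinol ether whose two carbons ortho to O1 are equivalent, strongly nucleophilic and six atoms from C4.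
- Stereochemistry: C3 comes from the chiral pool ((R)-glyceraldehyde acetonide); C2 is set by Felkin–Anh aryl addition (anti) and then Mitsunobu inversion, giving 2R,3R (2,3-cis). The ring closure touches neither centre.

Key step: step 6

Remark on the chemistry: ortho ester 12 forms as both epimers at its orthoester carbon; both give the same ion 13, so its SMILES carries no descriptor there.

**Step 1**
Reactants: 1 4-bromo-1,2-bis(benzyloxy)benzene; 2 (R)-2,2-dimethyl-1,3-dioxolane-4-carbaldehyde
Product: 4 (S)-[3,4-bis(benzyloxy)phenyl][(4R)-2,2-dimethyl-1,3-dioxolan-4-yl]methanol, via arylmagnesium bromide 3 (not isolated)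
Conditions: Mg turnings, THF, 50 °C; then 2 (freshly distilled), THF, −78 °C to 0 °C; aq. NH4Cl
Reagents that add atoms: none
Why: Grignard addition to an α-alkoxy aldehyde under Felkin–Anh control (aryl anti to the α C–O bond, past the hydrogen) should favour the anti (S)-carbinol beside the (R)-centre carried over from 2, with only moderate selectivity expected and the minor syn epimer removed by chromatography.

**Step 2**
Reactants: 4 (S)-[3,4-bis(benzyloxy)phenyl][(4R)-2,2-dimethyl-1,3-dioxolan-4-yl]methanol; 5 3,5-bis(benzyloxy)phenol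
Product: 6 (4R)-4-{(R)-[3,4-bis(benzyloxy)phenyl][3,5-bis(benzyloxy)phenoxy]methyl}-2,2-dimethyl-1,3-dioxolane
Conditions: PPh3, DIAD, toluene, 0 °C to rt
Reagents that add atoms: none
Why: Mitsunobu etherification, in which the phenol displaces the alkoxyphosphonium ion by SN2 with inversion (S to R at the benzylic carbon), should turn the anti alcohol into the syn (threo) aryl ether that maps onto the 2,3-cis flavan, the non-polar solvent and low temperature holding back ionisation of the electron-rich benzylic centre.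

**Step 3**
Reactants: 6 (4R)-4-{(R)-[3,4-bis(benzyloxy)phenyl][3,5-bis(benzyloxy)phenoxy]methyl}-2,2-dimethyl-1,3-dioxolane
Product: 7 (2R,3R)-3-[3,4-bis(benzyloxy)phenyl]-3-[3,5-bis(benzyloxy)phenoxy]propane-1,2-diol
Conditions: AcOH–H2O–THF (4:1:1), 45 °C
Reagents that add atoms: none
Why: Acid-catalysed ketal hydrolysis should free the vicinal diol while the benzyl ethers and the secondary benzylic aryl ether (deactivated towards ionisation by its two β-oxygens) survive, so no stereocenter changes.

**Step 4**
Reactants: 8 1-(benzyloxy)-4-bromo-2-methoxybenzene; 9 tetramethyl orthocarbonate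
Product: 11 1-(benzyloxy)-2-methoxy-4-(trimethoxymethyl)benzene, via arylmagnesium bromide 10 (not isolated)
Conditions: Mg turnings, THF, 50 °C; then 9 (excess), toluene, 80 °C; cold aq. NaHCO3
Reagents that add atoms: none
Why: Tschitschibabin orthoester synthesis, in which the aryl Grignard reagent displaces one methoxide of the orthocarbonate through a magnesium-assisted trimethoxycarbenium ion, should stop at the less electrophilic aryl ortho ester when 9 is in excess.

**Step 5**
Reactants: 7 (2R,3R)-3-[3,4-bis(benzyloxy)phenyl]-3-[3,5-bis(benzyloxy)phenoxy]propane-1,2-diol; 11 1-(benzyloxy)-2-methoxy-4-(trimethoxymethyl)benzene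
Product: 12 (4R)-2-[4-(benzyloxy)-3-methoxyphenyl]-4-{(R)-[3,4-bis(benzyloxy)phenyl][3,5-bis(benzyloxy)phenoxy]methyl}-2-methoxy-1,3-dioxolane (both epimers at C2 of the dioxolane)
Conditions: PPTS (cat.), 4 Å molecular sieves, CH2Cl2, rt; then Et3N
Reagents that add atoms: none
Why: Acid-catalysed transorthoesterification, driven by entropy and removal of methanol, should close the 1,2-diol to the five-membered cyclic ortho ester as both epimers at the new orthoester carbon (irrelevant, since that carbon becomes planar in step 6), the weak acid not ionising it far enough for ring closure.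

**Step 6**
Reactants: 12 (4R)-2-[4-(benzyloxy)-3-methoxyphenyl]-4-{(R)-[3,4-bis(benzyloxy)phenyl][3,5-bis(benzyloxy)phenoxy]methyl}-2-methoxy-1,3-dioxolane
Product: 14 (2R,3R)-5,7-bis(benzyloxy)-2-[3,4-bis(benzyloxy)phenyl]-3,4-dihydro-2H-chromen-3-yl 4-(benzyloxy)-3-methoxybenzoate, via dioxolanylium triflate 13 (not isolated)
Conditions: TMSOTf, 2,6-di-tert-butyl-4-methylpyridine, CH2Cl2 (high dilution), −78 °C to rt; aq. NaHCO3
Reagents that add atoms: none
Why: Proposed new method: TMSOTf should remove the methoxy group of the ortho ester as MeOSiMe3 to give the 2-aryl-1,3-dioxolan-2-ylium ion 13, whose primary O–CH2 carbon (C4 of the flavan) is an oxonium-type alkylating centre; the tethered 3,5-bis(benzyloxy)phenoxy ring attacks it with the carbon ortho to O1 in an SN2 (Ar2-6) displacement, the ring oxygen leaves as the carbonyl oxygen of the C3 ester, and the hindered pyridine deprotonates the Wheland intermediate. The closest known reaction types are the opening of acyloxonium ions at carbon by halide (Hanessian–Hullar and Prévost reactions, and the orthoester route from diols to acetoxy halides) and Friedel–Crafts cyclialkylation of electron-rich arenes by primary sulfonates with aryl participation; capture of the acyloxonium alkyl carbon by an arene is the new element. Ring C closes in a 6-(enolendo)-exo-tet mode, by backside attack on C4 with the leaving oxygen outside the new ring, which the dioxolane permits because the line of attack on C4 lies gauche to the C3–C2 bond as a six-membered transition state requires. No stereocenter is created or broken: the C3–O bond is never cleaved, so the vanillate appears on O3 with retention and the 2R,3R cis relationship from steps 1 and 2 is carried into the ring. The step needs attack at the primary C4 and not at the secondary C3 (a hindered 5-(enolendo)-exo-tet closure, disfavoured by the Baldwin rules) or at the cationic carbon (a seven-membered ring onto a crowded, aryl-stabilised centre), and attack by ring A and not ring B (one activating oxygen and only a five-membered ring available); the local symmetry of ring A makes its two ortho carbons equivalent, so a single chroman can form. High dilution and the non-nucleophilic base should guard against intermolecular alkylation and acid-induced ionisation of the product at C2.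

**Step 7**
Reactants: 14 (2R,3R)-5,7-bis(benzyloxy)-2-[3,4-bis(benzyloxy)phenyl]-3,4-dihydro-2H-chromen-3-yl 4-(benzyloxy)-3-methoxybenzoate
Product: 15 (2R,3R)-2-(3,4-dihydroxyphenyl)-5,7-dihydroxy-3,4-dihydro-2H-chromen-3-yl 4-hydroxy-3-methoxybenzoate
Conditions: H2 (1 atm), Pd(OH)2/C, THF–MeOH, rt
Reagents that add atoms: none
Why: Hydrogenolysis of the five benzyl aryl ethers should leave the ester and the cyclic benzylic C2–O1 ether intact, as is usual for benzylated flavan-3-ol esters, and affects no stereocenter.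

**Compound list**
1 | 4-bromo-1,2-bis(benzyloxy)benzene | Brc1ccc(OCc2ccccc2)c(OCc2ccccc2)c1 | starting material
2 | (R)-2,2-dimethyl-1,3-dioxolane-4-carbaldehyde | CC1(C)OC[C@H](C=O)O1 | starting material
3 | [3,4-bis(benzyloxy)phenyl]magnesium bromide | Br[Mg]c1ccc(OCc2ccccc2)c(OCc2ccccc2)c1 | intermediate
4 | (S)-[3,4-bis(benzyloxy)phenyl][(4R)-2,2-dimethyl-1,3-dioxolan-4-yl]methanol | CC1(C)OC[C@H]([C@@H](O)c2ccc(OCc3ccccc3)c(OCc3ccccc3)c2)O1 | intermediate
5 | 3,5-bis(benzyloxy)phenol | Oc1cc(OCc2ccccc2)cc(OCc2ccccc2)c1 | starting material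
6 | (4R)-4-{(R)-[3,4-bis(benzyloxy)phenyl][3,5-bis(benzyloxy)phenoxy]methyl}-2,2-dimethyl-1,3-dioxolane | CC1(C)OC[C@H]([C@H](Oc2cc(OCc3ccccc3)cc(OCc3ccccc3)c2)c2ccc(OCc3ccccc3)c(OCc3ccccc3)c2)O1 | intermediate
7 | (2R,3R)-3-[3,4-bis(benzyloxy)phenyl]-3-[3,5-bis(benzyloxy)phenoxy]propane-1,2-diol | OC[C@@H](O)[C@H](Oc1cc(OCc2ccccc2)cc(OCc2ccccc2)c1)c1ccc(OCc2ccccc2)c(OCc2ccccc2)c1 | intermediate
8 | 1-(benzyloxy)-4-bromo-2-methoxybenzene | COc1cc(Br)ccc1OCc1ccccc1 | starting material
9 | tetramethyl orthocarbonate | COC(OC)(OC)OC | starting material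
10 | [4-(benzyloxy)-3-methoxyphenyl]magnesium bromide | COc1cc([Mg]Br)ccc1OCc1ccccc1 | intermediate
11 | 1-(benzyloxy)-2-methoxy-4-(trimethoxymethyl)benzene | COc1cc(C(OC)(OC)OC)ccc1OCc1ccccc1 | intermediate
12 | (4R)-2-[4-(benzyloxy)-3-methoxyphenyl]-4-{(R)-[3,4-bis(benzyloxy)phenyl][3,5-bis(benzyloxy)phenoxy]methyl}-2-methoxy-1,3-dioxolane (both epimers at C2 of the dioxolane) | COc1cc(C2(OC)OC[C@H]([C@H](Oc3cc(OCc4ccccc4)cc(OCc4ccccc4)c3)c3ccc(OCc4ccccc4)c(OCc4ccccc4)c3)O2)ccc1OCc1ccccc1 | intermediate
13 | (4R)-2-[4-(benzyloxy)-3-methoxyphenyl]-4-{(R)-[3,4-bis(benzyloxy)phenyl][3,5-bis(benzyloxy)phenoxy]methyl}-1,3-dioxolan-2-ylium trifluoromethanesulfonate | COc1cc(C2=[O+]C[C@H]([C@H](Oc3cc(OCc4ccccc4)cc(OCc4ccccc4)c3)c3ccc(OCc4ccccc4)c(OCc4ccccc4)c3)O2)ccc1OCc1ccccc1.[O-]S(=O)(=O)C(F)(F)F | intermediate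
14 | (2R,3R)-5,7-bis(benzyloxy)-2-[3,4-bis(benzyloxy)phenyl]-3,4-dihydro-2H-chromen-3-yl 4-(benzyloxy)-3-methoxybenzoate | COc1cc(C(=O)O[C@@H]2Cc3c(OCc4ccccc4)cc(OCc4ccccc4)cc3O[C@@H]2c2ccc(OCc3ccccc3)c(OCc3ccccc3)c2)ccc1OCc1ccccc1 | intermediate
15 | (2R,3R)-2-(3,4-dihydroxyphenyl)-5,7-dihydroxy-3,4-dihydro-2H-chromen-3-yl 4-hydroxy-3-methoxybenzoate | COc1cc(C(=O)O[C@@H]2Cc3c(O)cc(O)cc3O[C@@H]2c2ccc(O)c(O)c2)ccc1O | target

**Count**
Total steps: 7. Longest linear sequence: 6 steps (1, 2, 3, 5, 6, 7); step 4 prepares ortho ester 11 in a side branch.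

**Steps most likely to fail**

Step 6. The dioxolanylium ion may fail to alkylate the arene at C4: capture at its cationic carbon by the arene, by triflate or by adventitious water would return hydroxy esters on work-up, and acid-induced ionisation at C2 could scramble that centre. The fallback uses known chemistry, sets out from 7 and returns at 14. Regioselective tosylation of the primary hydroxyl (TsCl, Et3N, cat. Bu2SnO, CH2Cl2) would give (2R,3R)-3-[3,4-bis(benzyloxy)phenyl]-3-[3,5-bis(benzyloxy)phenoxy]-2-hydroxypropyl 4-methylbenzenesulfonate F1. K2CO3 in MeOH would close the terminal epoxide (2R)-2-{(R)-[3,4-bis(benzyloxy)phenyl][3,5-bis(benzyloxy)phenoxy]methyl}oxirane F2 with C3 unchanged. Intramolecular Friedel–Crafts epoxide–arene cyclisation in (CF3)2CHOH (or with BF3·OEt2 at −78 °C), 6-endo at the terminal carbon, would give (2R,3R)-5,7-bis(benzyloxy)-2-[3,4-bis(benzyloxy)phenyl]-3,4-dihydro-2H-chromen-3-ol F3. Steglich esterification with commercial 4-(benzyloxy)-3-methoxybenzoic acid (EDC·HCl, DMAP, CH2Cl2) would then give 14.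

Step 2. The electron-rich benzylic alkoxyphosphonium ion may ionise before the weakly acidic phenol captures it, with loss of stereospecificity at C2 and elimination. The fallback sets out from 4 and returns at 6; it makes the aryl–oxygen bond (O1–C8a) instead and leaves the carbinol C–O bond intact in the arylation. Mitsunobu inversion with the far more acidic 4-nitrobenzoic acid (PPh3, DIAD, toluene) would give (R)-[3,4-bis(benzyloxy)phenyl][(4R)-2,2-dimethyl-1,3-dioxolan-4-yl]methyl 4-nitrobenzoate F4. Methanolysis (K2CO3, MeOH) would give the syn alcohol (R)-[3,4-bis(benzyloxy)phenyl][(4R)-2,2-dimethyl-1,3-dioxolan-4-yl]methanol F5. Its sodium alkoxide (NaH, DMF) would displace one fluoride of 1,3,5-trifluorobenzene (SNAr, retention at the carbinol carbon) to give (4R)-4-{(R)-[3,4-bis(benzyloxy)phenyl](3,5-difluorophenoxy)methyl}-2,2-dimethyl-1,3-dioxolane F6. BnONa in N-methylpyrrolidone with heating would replace the two remaining fluorides by benzyloxy groups to give 6.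

Step 1. Facial selectivity in the aryl addition may be poor (Felkin–Anh and competing transition states close in energy), leaving much material as the syn epimer. The fallback sets out from crude 4 (the unseparated epimer mixture) and returns at 4. Dess–Martin oxidation would converge both epimers on the ketone [3,4-bis(benzyloxy)phenyl][(4R)-2,2-dimethyl-1,3-dioxolan-4-yl]methanone F7. Chelation-controlled reduction with Zn(BH4)2 in Et2O at low temperature (zinc bridging the carbonyl oxygen and the adjacent dioxolane oxygen, hydride from the face of the C4 hydrogen) should return the anti alcohol 4, so stereocontrol moves from C–C bond formation to hydride delivery.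

**Further compounds**
F1 | step 6 | (2R,3R)-3-[3,4-bis(benzyloxy)phenyl]-3-[3,5-bis(benzyloxy)phenoxy]-2-hydroxypropyl 4-methylbenzenesulfonate | Cc1ccc(S(=O)(=O)OC[C@@H](O)[C@H](Oc2cc(OCc3ccccc3)cc(OCc3ccccc3)c2)c2ccc(OCc3ccccc3)c(OCc3ccccc3)c2)cc1
F2 | step 6 | (2R)-2-{(R)-[3,4-bis(benzyloxy)phenyl][3,5-bis(benzyloxy)phenoxy]methyl}oxirane | C1O[C@H]1[C@H](Oc1cc(OCc2ccccc2)cc(OCc2ccccc2)c1)c1ccc(OCc2ccccc2)c(OCc2ccccc2)c1
F3 | step 6 | (2R,3R)-5,7-bis(benzyloxy)-2-[3,4-bis(benzyloxy)phenyl]-3,4-dihydro-2H-chromen-3-ol | O[C@@H]1Cc2c(OCc3ccccc3)cc(OCc3ccccc3)cc2O[C@@H]1c1ccc(OCc2ccccc2)c(OCc2ccccc2)c1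
F4 | step 2 | (R)-[3,4-bis(benzyloxy)phenyl][(4R)-2,2-dimethyl-1,3-dioxolan-4-yl]methyl 4-nitrobenzoate | CC1(C)OC[C@H]([C@H](OC(=O)c2ccc([N+](=O)[O-])cc2)c2ccc(OCc3ccccc3)c(OCc3ccccc3)c2)O1
F5 | step 2 | (R)-[3,4-bis(benzyloxy)phenyl][(4R)-2,2-dimethyl-1,3-dioxolan-4-yl]methanol | CC1(C)OC[C@H]([C@H](O)c2ccc(OCc3ccccc3)c(OCc3ccccc3)c2)O1
F6 | step 2 | (4R)-4-{(R)-[3,4-bis(benzyloxy)phenyl](3,5-difluorophenoxy)methyl}-2,2-dimethyl-1,3-dioxolane | CC1(C)OC[C@H]([C@H](Oc2cc(F)cc(F)c2)c2ccc(OCc3ccccc3)c(OCc3ccccc3)c2)O1
F7 | step 1 | [3,4-bis(benzyloxy)phenyl][(4R)-2,2-dimethyl-1,3-dioxolan-4-yl]methanone | CC1(C)OC[C@H](C(=O)c2ccc(OCc3ccccc3)c(OCc3ccccc3)c2)O1
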